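**Assumption:** the SMILES is natural (2R,3′E,7′E)-α-tocotrienol; C‑2 is the only stereocentre. The phenolic OH is carried unprotected throughout.

## Retrosynthetic overview

1. Disconnect C2′–C3′ (sp3–sp2, B‑alkyl Suzuki) into the (S)-chroman-2-ethyl iodide 10 and the C14 (E,E)-vinyl iodide 16.
2. 16 comes from geraniol by propargylation and Zr‑catalysed methylalumination/iodination (sets 3′E; 7′E is inherited from geraniol).
3. 10 comes from chroman-2-acetate 8, whose pyran ring is closed by an enantioselective 6‑exo intramolecular oxa‑Michael addition of the phenol of (E)-enoate 7; this sets C‑2.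
4. 7 comes from trimethylhydroquinone + methyl vinyl ketone (aryl C–C bond), Wittig methylenation and cross‑metathesis with methyl acrylate.
5. Ring order: the benzene ring is bought; the pyran ring is the only ring made (formed transiently as a ketal in step 1, reopened, then closed for good in step 5).

## Fragment A (chroman)

**Step 1**
Reactants: 1 trimethylhydroquinone; 2 methyl vinyl ketone
Product: 3 (±)-2-methoxy-2,5,7,8-tetramethylchroman-6-ol
Conditions: HC(OMe)3, MeOH, cat. H2SO4, 0 °C → rt, Ar
Reagents that add atoms: trimethyl orthoformate COC(OC)OC / methanol CO (supply the OCH3)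
Why: Acid‑catalysed Friedel–Crafts‑type conjugate addition of the hydroquinone through its only free ring position to the enone, with the ketone trapped by the adjacent OH as a mixed methyl ketal, which fixes the regiochemistry.

**Step 2**
Reactants: 3
Product: 4 (±)-2,5,7,8-tetramethylchromane-2,6-diol (cyclic hemiketal, in equilibrium with 4-(2,5-dihydroxy-3,4,6-trimethylphenyl)butan-2-one)
Conditions: 1 M HCl, acetone/H2O, rt, degassed
Reagents that add atoms: water O
Why: Mild ketal hydrolysis of the mixed aryl/methyl ketal unmasks the methyl ketone as its ring–chain tautomer.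

**Step 3**
Reactants: 4
Product: 5 2,3,5-trimethyl-6-(3-methylbut-3-en-1-yl)benzene-1,4-diol
Conditions: Ph3PCH3Br (4 equiv), KOtBu (4 equiv), THF, 0 → 50 °C, Ar; aq. NH4Cl/Na2S2O4 work‑up (no strong acid)
Reagents that add atoms: methyltriphenylphosphonium bromide C[P+](c1ccccc1)(c1ccccc1)c1ccccc1.[Br-] (supplies CH2)
Why: Wittig methylenation of a lactol: excess ylide deprotonates the OH groups, the hemiketal opens to the phenoxide‑ketone and the ketone is methylenated; the product has no Michael acceptor, so nothing cyclises.

**Step 4**
Reactants: 5; 6 methyl acrylate (10 equiv)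
Product: 7 methyl (2E)-5-(2,5-dihydroxy-3,4,6-trimethylphenyl)-3-methylpent-2-enoate
Conditions: Hoveyda–Grubbs II (5 mol %, two portions), CH2Cl2, 40 °C, Ar; E isomer isolated by chromatography (minor Z removed)
Reagents that add atoms: none besides 6
Why: Olefin cross‑metathesis of a 1,1‑disubstituted alkene with an acrylate, driven by ethylene loss; it runs without base, so the free phenol does not add to the new enoate in a racemic background reaction.

**Step 5 (key ring closure)**
Reactants: 7
Product: 8 methyl [(2S)-6-hydroxy-2,5,7,8-tetramethylchroman-2-yl]acetate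
Conditions: chiral bifunctional iminophosphorane–thiourea superbase (tert‑leucine‑derived, 10 mol %), degassed toluene, rt, Ar; then recrystallisation (hexane/EtOAc) to ≥99 % ee
Reagents that add atoms: none
Why: Enantioselective 6‑exo‑trig intramolecular oxa‑Michael addition: the chiral base deprotonates the ortho OH while the thiourea binds the ester, delivering the phenoxide to the Si face of C‑3 of the (E)-enoate to give (S) at C‑2; the para OH cannot reach the acceptor.

The catalyst enantiomer is the one giving Si‑face attack, confirmed by the rotation of diol 9. (S) here is the same spatial arrangement as (R) in the target; only the CIP ranking changes.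

**Step 6**
Reactants: 8
Product: 9 (2S)-2-(2-hydroxyethyl)-2,5,7,8-tetramethylchroman-6-ol
Conditions: LiAlH4 (2.5 equiv), THF, 0 °C → rt; Rochelle salt work‑up
Reagents that add atoms: none
Why: Hydride reduction of the ester to the primary alcohol; reduction is much faster than any enolisation/retro‑Michael, so C‑2 is untouched, and the phenol is only deprotonated.

**Step 7**
Reactants: 9
Product: 10 (2S)-2-(2-iodoethyl)-2,5,7,8-tetramethylchroman-6-ol
Conditions: I2, PPh3, imidazole, CH2Cl2, 0 °C → rt
Reagents that add atoms: iodine II
Why: Appel‑type iodination (SN2 on the alkoxyphosphonium) is selective for the primary alcohol; the hindered phenol cannot be displaced.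

## Fragment B (side chain)

**Step 8**
Reactants: 11 geraniol
Product: 12 geranyl bromide, (2E)-1-bromo-3,7-dimethylocta-2,6-diene
Conditions: PBr3 (0.4 equiv), Et2O, −10 °C
Reagents that add atoms: phosphorus tribromide BrP(Br)Br
Why: SN2 bromination of the primary allylic alcohol at low temperature keeps the E geometry.

**Step 9**
Reactants: 12; 13 1-(trimethylsilyl)propyne
Product: 14 trimethyl[(5E)-6,10-dimethylundeca-5,9-dien-1-yn-1-yl]silane
Conditions: 13, n‑BuLi, THF, −78 → −20 °C; then 12, −78 → 0 °C
Reagents that add atoms: none besides 13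
Why: Propargylic lithiation of the silyl propyne and SN2 alkylation by the allylic bromide; the silyl group blocks the alkyne terminus, so the propargyl (not allenyl) product forms.

**Step 10**
Reactants: 14
Product: 15 (5E)-6,10-dimethylundeca-5,9-dien-1-yne
Conditions: K2CO3, MeOH, rt
Reagents that add atoms: none
Why: Methanolysis of the alkynyl C–Si bond (protodesilylation) leaves the trisubstituted alkenes untouched.

**Step 11**
Reactants: 15
Product: 16 (1E,5E)-1-iodo-2,6,10-trimethylundeca-1,5,9-triene
Conditions: AlMe3 (2.5 equiv), Cp2ZrCl2 (0.25 equiv), CH2Cl2, 0 °C → rt; then I2, THF, −30 → 0 °C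
Reagents that add atoms: trimethylaluminium C[Al](C)C (CH3); iodine II
Why: Negishi Zr‑catalysed carboalumination adds Me–Al syn across the terminal alkyne (Al terminal), and iodinolysis with retention gives the (E)-vinyl iodide; isolated alkenes do not react.

## Coupling

**Step 12**
Reactants: 10; 16
Product: 17 (2R)-2,5,7,8-tetramethyl-2-[(3E,7E)-4,8,12-trimethyltrideca-3,7,11-trien-1-yl]chroman-6-ol (α‑tocotrienol)
Conditions: 10, t‑BuLi (3.1 equiv), Et2O, −78 °C; 9‑MeO‑9‑BBN (2.5 equiv), THF, −78 °C → rt; then 16, Pd(dppf)Cl2 (5 mol %), AsPh3, aq. K3PO4, DMF, rt, degassed; aq. NH4Cl work‑up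
Reagents that add atoms: none
Why: B‑alkyl Suzuki–Miyaura coupling: the first equivalent of t‑BuLi makes the lithium phenoxide, Li–I exchange and borinate formation give the alkylborate, and Pd couples it with the vinyl iodide with retention of the E geometry; the stereocentre is not involved.

## Compound list

1 | trimethylhydroquinone (2,3,5-trimethylbenzene-1,4-diol) | Cc1cc(O)c(C)c(C)c1O | starting material
2 | methyl vinyl ketone | CC(=O)C=C | starting material
3 | (±)-2-methoxy-2,5,7,8-tetramethylchroman-6-ol | COC1(C)CCc2c(C)c(O)c(C)c(C)c2O1 | intermediate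
4 | (±)-2,5,7,8-tetramethylchromane-2,6-diol (hemiketal) | CC1(O)CCc2c(C)c(O)c(C)c(C)c2O1 | intermediate
5 | 2,3,5-trimethyl-6-(3-methylbut-3-en-1-yl)benzene-1,4-diol | C=C(C)CCc1c(C)c(O)c(C)c(C)c1O | intermediate
6 | methyl acrylate | C=CC(=O)OC | starting material
7 | methyl (2E)-5-(2,5-dihydroxy-3,4,6-trimethylphenyl)-3-methylpent-2-enoate | COC(=O)/C=C(C)/CCc1c(C)c(O)c(C)c(C)c1O | intermediate
8 | methyl [(2S)-6-hydroxy-2,5,7,8-tetramethylchroman-2-yl]acetate | COC(=O)C[C@]1(C)CCc2c(C)c(O)c(C)c(C)c2O1 | intermediate
9 | (2S)-2-(2-hydroxyethyl)-2,5,7,8-tetramethylchroman-6-ol | OCC[C@]1(C)CCc2c(C)c(O)c(C)c(C)c2O1 | intermediate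
10 | (2S)-2-(2-iodoethyl)-2,5,7,8-tetramethylchroman-6-ol | ICC[C@]1(C)CCc2c(C)c(O)c(C)c(C)c2O1 | intermediate
11 | geraniol | OC/C=C(C)/CCC=C(C)C | starting material
12 | geranyl bromide | BrC/C=C(C)/CCC=C(C)C | intermediate
13 | 1-(trimethylsilyl)propyne | CC#C[Si](C)(C)C | starting material
14 | trimethyl[(5E)-6,10-dimethylundeca-5,9-dien-1-yn-1-yl]silane | C[Si](C)(C)C#CCC/C=C(C)/CCC=C(C)C | intermediate
15 | (5E)-6,10-dimethylundeca-5,9-dien-1-yne | C#CCC/C=C(C)/CCC=C(C)C | intermediate
16 | (1E,5E)-1-iodo-2,6,10-trimethylundeca-1,5,9-triene | I/C=C(C)/CC/C=C(C)/CCC=C(C)C | intermediate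
17 | (2R,3′E,7′E)-α-tocotrienol | CC(C)=CCC/C(C)=C/CC/C(C)=C/CC[C@]1(C)CCc2c(C)c(O)c(C)c(C)c2O1 | target

## Step count

Total steps: 12. Longest linear sequence: 8 (steps 1–7, then 12); the side‑chain branch is 4 steps (8–11).

## Steps most likely to fail, with fallbacks

1. **Step 5** (enantioselectivity and rate of oxa‑Michael addition to a β,β‑disubstituted ester). Fallback: cyclise 7 with an achiral base (NaOMe) to racemic 8, saponify, and resolve the acid as its (S)-α‑methylbenzylamine salt. The unwanted enantiomer is recycled by base‑induced retro‑Michael/re‑addition, and the resolved acid is reduced to 9.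
2. **Step 4** (cross‑metathesis of a 1,1‑disubstituted alkene bearing a free hydroquinone; E/Z ratio). Fallback: build the enoate by olefination instead. Trap the open form of 4 as its bis‑allyl ether ketone, run a Horner–Wadsworth–Emmons reaction with trimethyl phosphonoacetate, separate the E isomer, and remove the allyl groups under non‑basic Pd(0)/dimedone conditions to reach 7.
3. **Step 12** (halogen–lithium exchange and Suzuki coupling with an unprotected phenol). Fallback: silylate the 6‑OH of 10 (TBS), convert the iodide to the alkylzinc iodide (Zn, LiCl) and Negishi‑couple with 16 under Pd catalysis, then remove the silyl group with TBAF.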